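**Plan**

- Ring A of gnetupendin B (C1 styryl, C2 benzyl, C3 OH, C4 H, C5 OH, C6 H) has two meta oxygens with an unsubstituted C4 between them. The retrosynthesis cuts C3–C4, C5–C6 and C2–C3, which leaves a vinylketene (C3, C6, C1, C2, stored as a 4-benzyl-3-styrylcyclobutenone) and a terminal siloxyalkyne (C4, C5).
- The cyclobutenone is then cut at the ring–styryl bond (alkenyllithium plus a 3-ethoxycyclobutenone) and across the four-membered ring (a benzylketene plus ethoxyacetylene).
- Forward: ring B acid chloride, ketene/ethoxyacetylene (2+2), addition of the ring C styryllithium with enone transposition, benzannulation that builds ring A between rings B and C, then one fluoride step that removes all four silyl groups.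
- Stereochemistry: the E alkene is the only stereo element. It is set by a Takai olefination of silylated vanillin and carried through iodine–lithium exchange with retention. The sp3 centre of the cyclobutenones is racemic and vanishes when ring A aromatises.

Key step: step 9

Assumption: (triisopropylsilyloxy)ethyne is taken to be isolable and to survive 80 °C long enough to react, as its 2-alkyl homologues do.

Abbreviations: TBS = tert-butyldimethylsilyl; TIPS = triisopropylsilyl; ArB = 3,4-bis(tert-butyldimethylsilyloxy)phenyl; ArC = 4-(tert-butyldimethylsilyloxy)-3-methoxyphenyl.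

**Route**

Step 1
Reactants: 1 dihydrocaffeic acid [3-(3,4-dihydroxyphenyl)propanoic acid]
Product: 2 tert-butyldimethylsilyl 3-[3,4-bis(tert-butyldimethylsilyloxy)phenyl]propanoate
Conditions: TBSCl (3.5 equiv), imidazole (7 equiv), DMF, rt
Reagents that add atoms: tert-butyldimethylsilyl chloride, CC(C)(C)[Si](C)(C)Cl
Why: Imidazole-promoted silylation should cap both phenols and the acid in one operation, and the silyl ester is the handle for the next step; no stereocentre is involved.

Step 2
Reactants: 2 tert-butyldimethylsilyl 3-[3,4-bis(tert-butyldimethylsilyloxy)phenyl]propanoate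
Product: 3 3-[3,4-bis(tert-butyldimethylsilyloxy)phenyl]propanoyl chloride
Conditions: (COCl)2 (1.2 equiv), DMF (cat.), CH2Cl2, 0 °C to rt; used crude
Reagents that add atoms: oxalyl chloride, ClC(=O)C(=O)Cl
Why: Chlorination of a silyl ester by the Vilsmeier chloride releases TBSCl instead of HCl, so the acid chloride should form under neutral conditions that the aryl silyl ethers tolerate.

Step 3
Reactants: 3 3-[3,4-bis(tert-butyldimethylsilyloxy)phenyl]propanoyl chloride; 4 ethoxyacetylene
Product: 6 rac-4-[3,4-bis(tert-butyldimethylsilyloxy)benzyl]-3-ethoxycyclobut-2-en-1-one, via ketene 5 (not isolated)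
Conditions: 4 (3 equiv), Et3N (1.2 equiv, slow addition), Et2O, 0 °C to rt
Reagents that add atoms: none
Why: Dehydrochlorination gives the monoalkylketene 5, which should undergo the thermal ketene–ynol ether (2+2) cycloaddition with the nucleophilic CH terminus of 4 bonding to the ketene carbonyl carbon, so the benzyl-bearing carbon lies between C=O and C–OEt; the new sp3 centre is racemic and is erased in step 9.

Step 4
Reactants: 7 vanillin
Product: 8 4-(tert-butyldimethylsilyloxy)-3-methoxybenzaldehyde
Conditions: TBSCl (1.2 equiv), imidazole (2.5 equiv), DMF, rt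
Reagents that add atoms: tert-butyldimethylsilyl chloride, CC(C)(C)[Si](C)(C)Cl
Why: Standard imidazole-promoted silylation of a phenol; the aldehyde is untouched.

Step 5
Reactants: 8 4-(tert-butyldimethylsilyloxy)-3-methoxybenzaldehyde; 9 iodoform
Product: 10 tert-butyl{4-[(E)-2-iodoethenyl]-2-methoxyphenoxy}dimethylsilane
Conditions: CrCl2 (6 equiv), 9 (2 equiv), THF–1,4-dioxane (1:6), 0 °C to rt
Reagents that add atoms: none
Why: Takai olefination: the geminal dichromium species formed from iodoform and divalent chromium adds to the aldehyde and eliminates to the alkenyl iodide with E geometry, which is the only stereo element of the target.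

Step 6
Reactants: 10 tert-butyl{4-[(E)-2-iodoethenyl]-2-methoxyphenoxy}dimethylsilane; 6 rac-4-[3,4-bis(tert-butyldimethylsilyloxy)benzyl]-3-ethoxycyclobut-2-en-1-one
Product: 13 rac-4-[3,4-bis(tert-butyldimethylsilyloxy)benzyl]-3-[(E)-2-(4-tert-butyldimethylsilyloxy-3-methoxyphenyl)ethenyl]cyclobut-2-en-1-one, via alkenyllithium 11 (not isolated), via cyclobutenol 12 (not isolated)
Conditions: 10, t-BuLi (2.0 equiv), Et2O, −78 °C; then 6 in THF, −78 °C; then 1 M aq HCl, THF, 0 °C, short contact
Reagents that add atoms: water, O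
Why: Iodine–lithium exchange keeps the E geometry, the alkenyllithium adds 1,2 to the vinylogous ester, and mild acid hydrolysis of the enol ether with loss of the doubly allylic hydroxyl (Stork–Danheiser-type transposition) should leave the carbonyl on the former C–OEt carbon; the ring stereocentre stays racemic.

Step 7
Reactants: 14 trimethylsilylacetylene
Product: 17 triisopropyl{[2-(trimethylsilyl)ethynyl]oxy}silane, via lithium acetylide 15 (not isolated), via lithium ynolate 16 (not isolated)
Conditions: n-BuLi (1.0 equiv), THF, −78 °C; transfer into t-BuOOLi [from t-BuOOH and LiN(SiMe3)2, THF, −78 °C], −78 to 0 °C; TIPSOTf (1.2 equiv), −78 °C to rt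
Reagents that add atoms: tert-butyl hydroperoxide, CC(C)(C)OO; triisopropylsilyl trifluoromethanesulfonate, CC(C)[Si](OS(=O)(=O)C(F)(F)F)(C(C)C)C(C)C
Why: Oxygen transfer from lithium tert-butyl peroxide to a lithium acetylide gives the ynolate (acetylide oxidation), and the bulky silyl triflate is expected to silylate this ambident anion on oxygen, as triisopropylsilylation of ynolates generally does.

Step 8
Reactants: 17 triisopropyl{[2-(trimethylsilyl)ethynyl]oxy}silane
Product: 18 (ethynyloxy)triisopropylsilane [(triisopropylsilyloxy)ethyne]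
Conditions: K2CO3 (0.2 equiv), MeOH–THF, 0 °C, short contact; pentane extraction, handled cold as a concentrated solution
Reagents that add atoms: none
Why: Base-catalysed methanolysis of an alkynyl–SiMe3 bond (protodesilylation) should be much faster than attack at the hindered triisopropylsilyl oxygen, leaving the terminal siloxyalkyne.

Step 9
Reactants: 13 rac-4-[3,4-bis(tert-butyldimethylsilyloxy)benzyl]-3-[(E)-2-(4-tert-butyldimethylsilyloxy-3-methoxyphenyl)ethenyl]cyclobut-2-en-1-one; 18 (ethynyloxy)triisopropylsilane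
Product: 23 2-[3,4-bis(tert-butyldimethylsilyloxy)benzyl]-3-[(E)-2-(4-tert-butyldimethylsilyloxy-3-methoxyphenyl)ethenyl]-5-(triisopropylsilyloxy)phenol, via vinylketene 19 (not isolated), via vinylcyclobutenone 20 (not isolated), via dienylketene 21 (not isolated), via cyclohexadienone 22 (not isolated)
Conditions: 18 (2 equiv), toluene, 80 °C, then 110 °C if 20 persists, argon
Reagents that add atoms: none
Why: Thermal four-electron conrotatory opening of 13 (benzyl group turning outward) gives vinylketene 19, whose ketene C=C adds to 18 in a polarity-controlled (2+2) to give the 4-alkenyl-3-siloxycyclobutenone 20 (new bonds C3–C4 and C5–C6 of ring A), and 20 opens again to dienylketene 21. Ring A is then closed by a thermal disrotatory six-electron electrocyclisation of 21 that joins the ketene carbon C3 to the benzyl-bearing terminus C2, and cyclohexadienone 22 tautomerises to phenol 23. This is the Danheiser benzannulation of a cyclobutenone with a siloxyalkyne, the known route to resorcinol monosilyl ethers, applied here to a 3-alkenyl-4-benzyl cyclobutenone. No stereocentre is created: the racemic centre of 13 and the transient centres of 20 and 22 all end as sp2 carbons, and the E styryl bond is only cross-conjugated with the ketene in 19 and 21 and so has no electrocyclic path of its own. The one selectivity needed is the orientation of the (2+2), and the oxygen lone pair of 18 secures it by making the CH terminus nucleophilic so that it bonds to the electrophilic ketene carbon, which places the two ring oxygens meta with the bare C4 between them. An excess of 18 should keep capture of 19 faster than its self-reaction or its acylation of the product phenol.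

Step 10
Reactants: 23 2-[3,4-bis(tert-butyldimethylsilyloxy)benzyl]-3-[(E)-2-(4-tert-butyldimethylsilyloxy-3-methoxyphenyl)ethenyl]-5-(triisopropylsilyloxy)phenol
Product: 24 gnetupendin B
Conditions: Bu4NF (5 equiv), AcOH (5 equiv), degassed THF, 0 °C to rt, argon
Reagents that add atoms: none
Why: Fluoride-induced desilylation should cleave all four aryl silyl ethers at once, while acetic acid keeps the liberated catechol and resorcinol protonated so that the electron-rich stilbene sees neither strong base nor strong acid; the E alkene is untouched.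

**Compound list**

1 | dihydrocaffeic acid, 3-(3,4-dihydroxyphenyl)propanoic acid | OC(=O)CCc1ccc(O)c(O)c1 | starting material
2 | tert-butyldimethylsilyl 3-ArB-propanoate | CC(C)(C)[Si](C)(C)OC(=O)CCc1ccc(O[Si](C)(C)C(C)(C)C)c(O[Si](C)(C)C(C)(C)C)c1 | intermediate
3 | 3-ArB-propanoyl chloride | O=C(Cl)CCc1ccc(O[Si](C)(C)C(C)(C)C)c(O[Si](C)(C)C(C)(C)C)c1 | intermediate
4 | ethoxyacetylene | CCOC#C | starting material
5 | 3-ArB-prop-1-en-1-one, the (ArB-methyl)ketene, formed in the flask | O=C=CCc1ccc(O[Si](C)(C)C(C)(C)C)c(O[Si](C)(C)C(C)(C)C)c1 | intermediate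
6 | rac-4-(ArB-methyl)-3-ethoxycyclobut-2-en-1-one, one enantiomer drawn | CCOC1=CC(=O)[C@@H]1Cc1ccc(O[Si](C)(C)C(C)(C)C)c(O[Si](C)(C)C(C)(C)C)c1 | intermediate
7 | vanillin | COc1cc(C=O)ccc1O | starting material
8 | 4-(tert-butyldimethylsilyloxy)-3-methoxybenzaldehyde | COc1cc(C=O)ccc1O[Si](C)(C)C(C)(C)C | intermediate
9 | iodoform | IC(I)I | starting material
10 | tert-butyl{4-[(E)-2-iodoethenyl]-2-methoxyphenoxy}dimethylsilane | COc1cc(/C=C/I)ccc1O[Si](C)(C)C(C)(C)C | intermediate
11 | [(E)-2-ArC-ethenyl]lithium, formed in the flask | COc1cc(/C=C/[Li])ccc1O[Si](C)(C)C(C)(C)C | intermediate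
12 | 4-(ArB-methyl)-3-ethoxy-1-[(E)-2-ArC-ethenyl]cyclobut-2-en-1-ol, formed as its lithium alkoxide, racemic mixture of diastereomers, ring centres not assigned | CCOC1=CC(O)(/C=C/c2ccc(O[Si](C)(C)C(C)(C)C)c(OC)c2)C1Cc3ccc(O[Si](C)(C)C(C)(C)C)c(O[Si](C)(C)C(C)(C)C)c3 | intermediate
13 | rac-4-(ArB-methyl)-3-[(E)-2-ArC-ethenyl]cyclobut-2-en-1-one, one enantiomer drawn | O=C1C=C(/C=C/c2ccc(O[Si](C)(C)C(C)(C)C)c(OC)c2)[C@@H]1Cc3ccc(O[Si](C)(C)C(C)(C)C)c(O[Si](C)(C)C(C)(C)C)c3 | intermediate
14 | trimethylsilylacetylene | C#C[Si](C)(C)C | starting material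
15 | lithium (trimethylsilyl)acetylide, formed in the flask | [Li]C#C[Si](C)(C)C | intermediate
16 | lithium 2-(trimethylsilyl)ethynolate, formed in the flask | [Li+].[O-]C#C[Si](C)(C)C | intermediate
17 | triisopropyl{[2-(trimethylsilyl)ethynyl]oxy}silane | C[Si](C)(C)C#CO[Si](C(C)C)(C(C)C)C(C)C | intermediate
18 | (ethynyloxy)triisopropylsilane, (triisopropylsilyloxy)ethyne | C#CO[Si](C(C)C)(C(C)C)C(C)C | intermediate
19 | (3E)-5-ArB-3-[(E)-2-ArC-ethenyl]penta-1,3-dien-1-one, the vinylketene, formed in the flask | O=C=C/C(/C=C/c2ccc(O[Si](C)(C)C(C)(C)C)c(OC)c2)=C/Cc3ccc(O[Si](C)(C)C(C)(C)C)c(O[Si](C)(C)C(C)(C)C)c3 | intermediate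
20 | rac-4-[(1E,3E)-5-ArB-1-ArC-penta-1,3-dien-3-yl]-3-(triisopropylsilyloxy)cyclobut-2-en-1-one, the (2+2) adduct, one enantiomer drawn, formed in the flask | O=C1C=C(O[Si](C(C)C)(C(C)C)C(C)C)[C@H]1/C(/C=C/c2ccc(O[Si](C)(C)C(C)(C)C)c(OC)c2)=C/Cc3ccc(O[Si](C)(C)C(C)(C)C)c(O[Si](C)(C)C(C)(C)C)c3 | intermediate
21 | (3E,5E)-7-ArB-5-[(E)-2-ArC-ethenyl]-3-(triisopropylsilyloxy)hepta-1,3,5-trien-1-one, the dienylketene with the ketene arm and C5 cis across C3=C4, formed in the flask | O=C=C/C(O[Si](C(C)C)(C(C)C)C(C)C)=C\C(\C=C\c2ccc(O[Si](C)(C)C(C)(C)C)c(OC)c2)=C\Cc3ccc(O[Si](C)(C)C(C)(C)C)c(O[Si](C)(C)C(C)(C)C)c3 | intermediate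
22 | rac-6-(ArB-methyl)-5-[(E)-2-ArC-ethenyl]-3-(triisopropylsilyloxy)cyclohexa-2,4-dien-1-one, one enantiomer drawn, formed in the flask | O=C1C=C(O[Si](C(C)C)(C(C)C)C(C)C)C=C(/C=C/c2ccc(O[Si](C)(C)C(C)(C)C)c(OC)c2)[C@@H]1Cc3ccc(O[Si](C)(C)C(C)(C)C)c(O[Si](C)(C)C(C)(C)C)c3 | intermediate
23 | 2-(ArB-methyl)-3-[(E)-2-ArC-ethenyl]-5-(triisopropylsilyloxy)phenol (ring A: C3 OH free, C5 O-TIPS) | COc1cc(/C=C/c2cc(O[Si](C(C)C)(C(C)C)C(C)C)cc(O)c2Cc2ccc(O[Si](C)(C)C(C)(C)C)c(O[Si](C)(C)C(C)(C)C)c2)ccc1O[Si](C)(C)C(C)(C)C | intermediate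
24 | gnetupendin B | COc1cc(/C=C/c2cc(O)cc(O)c2Cc2ccc(O)c(O)c2)ccc1O | target

**Step count and risks**

Total step count: 10. Longest linear sequence: 6 steps (steps 1, 2, 3, 6, 9, 10; compounds 1, 2, 3, 6, 13, 23, 24).

Steps most likely to fail:

Step 9. The terminal siloxyalkyne may rearrange by 1,3-silyl shift to a silylketene, or oligomerise, at the temperature needed to open 13. Vinylketene 19 would then be lost to self-reaction or to acylation of the product phenol. Migration of the ring double bond of 13 to the 2-benzyl isomer would be harmless, since the same cascade would then give the regioisomeric monosilyl ether, which step 10 would convert into the same product. The fallback sets out from 13 and replaces the siloxyalkyne by an alkoxyethyne, the original partner class of this benzannulation, which cannot undergo the silyl shift. 2-(Trimethylsilyl)ethanol, KH and trichloroethylene in THF should give (E)-1,2-dichloro-1-[2-(trimethylsilyl)ethoxy]ethene F1. n-BuLi (2.2 equiv) at −78 °C should convert it into lithium [2-(trimethylsilyl)ethoxy]ethynide F2, which methanol protonates to [2-(ethynyloxy)ethyl]trimethylsilane F3. Heating 13 with F3 in toluene at 80 °C should give 2-(ArB-methyl)-3-[(E)-2-ArC-ethenyl]-5-[2-(trimethylsilyl)ethoxy]phenol F4 by the same cascade. Bu4NF in DMF at 60 °C should then remove the three TBS groups and fragment the 2-(trimethylsilyl)ethyl ether, and the route is rejoined at 24.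

Step 8. Cleavage of the O–Si bond, or addition of methanol to the ynol ether, may compete with C–Si methanolysis, and the volatile product may be lost on concentration. The fallback sets out from 17 and omits the desilylation. Heating 17 with 13 under the conditions of step 9 should give 2-(ArB-methyl)-3-[(E)-2-ArC-ethenyl]-5-(triisopropylsilyloxy)-6-(trimethylsilyl)phenol F5. The orientation of the (2+2) is reinforced here, because positive charge develops on a carbon that is both attached to oxygen and beta to silicon. Ipso-protodesilylation of F5 with CF3CO2H (2 equiv) in CH2Cl2 at 0 °C, at the carbon flanked by two oxygens, should then return the route at 23.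

Step 3. Amine-catalysed dimerisation and oligomerisation of the monoalkylketene 5 may outrun its cycloaddition to 4. The fallback sets out from 4 and generates 5 slowly and amine-free by a Wolff rearrangement. Purchased 3,4-dihydroxyphenylacetic acid is silylated (TBSCl, imidazole, DMF) to tert-butyldimethylsilyl 2-ArB-acetate F6. Oxalyl chloride with catalytic DMF converts this into 2-ArB-acetyl chloride F7, and excess diazomethane in Et2O at 0 °C gives 1-diazo-3-ArB-propan-2-one F8. Irradiation of F8 at 365 nm in CH2Cl2 with an excess of 4 should release 5 at low stationary concentration, and its (2+2) with 4 rejoins the route at 6.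

**Further compounds**

F1 | step 9 | (E)-1,2-dichloro-1-[2-(trimethylsilyl)ethoxy]ethene | C[Si](C)(C)CCO/C(Cl)=C\Cl
F2 | step 9 | lithium [2-(trimethylsilyl)ethoxy]ethynide | [Li]C#COCC[Si](C)(C)C
F3 | step 9 | [2-(ethynyloxy)ethyl]trimethylsilane | C#COCC[Si](C)(C)C
F4 | step 9 | 2-(ArB-methyl)-3-[(E)-2-ArC-ethenyl]-5-[2-(trimethylsilyl)ethoxy]phenol | COc1cc(/C=C/c2cc(OCC[Si](C)(C)C)cc(O)c2Cc2ccc(O[Si](C)(C)C(C)(C)C)c(O[Si](C)(C)C(C)(C)C)c2)ccc1O[Si](C)(C)C(C)(C)C
F5 | step 8 | 2-(ArB-methyl)-3-[(E)-2-ArC-ethenyl]-5-(triisopropylsilyloxy)-6-(trimethylsilyl)phenol | COc1cc(/C=C/c2cc(O[Si](C(C)C)(C(C)C)C(C)C)c([Si](C)(C)C)c(O)c2Cc2ccc(O[Si](C)(C)C(C)(C)C)c(O[Si](C)(C)C(C)(C)C)c2)ccc1O[Si](C)(C)C(C)(C)C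
F6 | step 3 | tert-butyldimethylsilyl 2-[3,4-bis(tert-butyldimethylsilyloxy)phenyl]acetate | CC(C)(C)[Si](C)(C)OC(=O)Cc1ccc(O[Si](C)(C)C(C)(C)C)c(O[Si](C)(C)C(C)(C)C)c1
F7 | step 3 | 2-[3,4-bis(tert-butyldimethylsilyloxy)phenyl]acetyl chloride | O=C(Cl)Cc1ccc(O[Si](C)(C)C(C)(C)C)c(O[Si](C)(C)C(C)(C)C)c1
F8 | step 3 | 1-diazo-3-[3,4-bis(tert-butyldimethylsilyloxy)phenyl]propan-2-one | [N-]=[N+]=CC(=O)Cc1ccc(O[Si](C)(C)C(C)(C)C)c(O[Si](C)(C)C(C)(C)C)c1
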